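**Retrosynthetic overview**
1. Target 17 ⇐ Suzuki–Miyaura alkenylation of aryl chloride 15 with hydroxypropenyl boronate 16; 15 ⇐ LiAlH4 reduction of the trans,trans-diester 14.
2. 14 ⇐ key step: double catalytic asymmetric dearomative hydrogenation of the fully aromatic bis-benzofuran 12 (sets C2 and C2'), then C3/C3' epimerisation to trans in the same pot.
3. 12 ⇐ two successive C2–H arylations run on an I > Br > Cl reactivity gradient: 2 + 10 → 11, then 11 + 7 → 12.
4. 7 and 10 ⇐ one-pot benzofuran annulation of 5-halo-o-vanillins with ethyl diazoacetate; 4 ⇐ o-vanillin.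
5. Ring order: the two furan rings are made separately as aromatic benzofurans, joined, then converted together into the two trans-dihydrofuran rings.

Assumption: the facial sense of the Ru–NHC catalyst on this new substrate class cannot be read from precedent, so the route is written for the ligand enantiomer giving (2R,2'R), which is fixed in a test hydrogenation of 11. Compounds 1, 3, 5, 8 and 16 are taken as commercial.

**Route**

Step 1
Reactants: 1 4-iodo-2-methoxyphenol
Product: 2 4-iodo-2-methoxyphenyl pivalate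
Conditions: PivCl (1.2 equiv), Et3N, DMAP (5 mol%), CH2Cl2, 0 °C to rt
Reagents that add atoms: pivaloyl chloride, CC(C)(C)C(=O)Cl
Why: DMAP-catalysed O-acylation gives a base-robust aryl ester that keeps the ring-A phenol masked (no quinone methide can form at the epimerisation stage) and is later removed by the hydride reduction without a separate step.

Step 2
Reactants: 3 o-vanillin (2-hydroxy-3-methoxybenzaldehyde)
Product: 4 5-chloro-2-hydroxy-3-methoxybenzaldehyde
Conditions: NCS (1.05 equiv), TsOH·H2O (10 mol%), MeCN, rt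
Reagents that add atoms: N-chlorosuccinimide, O=C1CCC(=O)N1Cl
Why: Electrophilic aromatic chlorination goes para to the phenol OH (both ortho positions are blocked and the CHO group is meta-directing to the same carbon), as in the well-known 5-bromination of o-vanillin.

Step 3
Reactants: 4 5-chloro-2-hydroxy-3-methoxybenzaldehyde; 5 ethyl diazoacetate
Product: 7 ethyl 5-chloro-7-methoxybenzofuran-3-carboxylate, via cyclic hemiacetal 6 (not isolated)
Conditions: HBF4·OEt2 (10 mol%), CH2Cl2, rt; then conc. H2SO4, rt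
Reagents that add atoms: none
Why: Acid-catalysed addition of the diazoester to the salicylaldehyde with 1,2-aryl shift and loss of N2 (Roskamp-type homologation) gives a 2-aryl-3-oxopropanoate that closes to the 2-hydroxy-dihydrobenzofuran, and H2SO4 dehydrates it to the benzofuran-3-carboxylate.

Step 4
Reactants: 8 5-bromo-2-hydroxy-3-methoxybenzaldehyde; 5 ethyl diazoacetate
Product: 10 ethyl 5-bromo-7-methoxybenzofuran-3-carboxylate, via cyclic hemiacetal 9 (not isolated)
Conditions: HBF4·OEt2 (10 mol%), CH2Cl2, rt; then conc. H2SO4, rt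
Reagents that add atoms: none
Why: Same salicylaldehyde/diazoacetate benzofuran annulation (aryl-shift homologation, hemiacetal closure, dehydration) as in step 3, which tolerates the aryl bromide.

Step 5
Reactants: 10 ethyl 5-bromo-7-methoxybenzofuran-3-carboxylate; 2 4-iodo-2-methoxyphenyl pivalate (1.2 equiv)
Product: 11 ethyl 5-bromo-7-methoxy-2-[3-methoxy-4-(pivaloyloxy)phenyl]benzofuran-3-carboxylate
Conditions: Pd(OAc)2 (5 mol%), Ag2O (0.75 equiv), 2-nitrobenzoic acid (1.5 equiv), HFIP, 30 °C
Reagents that add atoms: none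
Why: Silver-promoted Pd-catalysed direct C–H arylation of a benzofuran with an aryl iodide occurs at the only furan C–H (C2, acidified by the 3-ester) near room temperature, where the C–Br bond of 10 does not undergo oxidative addition, so 10 cannot oligomerise.

Step 6
Reactants: 11 ethyl 5-bromo-7-methoxy-2-[3-methoxy-4-(pivaloyloxy)phenyl]benzofuran-3-carboxylate; 7 ethyl 5-chloro-7-methoxybenzofuran-3-carboxylate (1.2 equiv)
Product: 12 diethyl 5'-chloro-7,7'-dimethoxy-2-[3-methoxy-4-(pivaloyloxy)phenyl]-[5,2'-bibenzofuran]-3,3'-dicarboxylate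
Conditions: PdCl(C3H5)(dppb) (2 mol%), KOAc (2 equiv), DMA, 120 °C
Reagents that add atoms: none
Why: Pd(0)-catalysed direct arylation by concerted metalation–deprotonation joins the Ar–Br of 11 (which has no C2–H and cannot self-couple) to the C2–H of 7, while the electron-rich Ar–Cl of 7 is inert with a simple diphosphine and the pivalate survives the acetate base.

Step 7
Reactants: 12 diethyl 5'-chloro-7,7'-dimethoxy-2-[3-methoxy-4-(pivaloyloxy)phenyl]-[5,2'-bibenzofuran]-3,3'-dicarboxylate
Product: 14 diethyl (2R,3R,2'R,3'R)-5'-chloro-7,7'-dimethoxy-2-[3-methoxy-4-(pivaloyloxy)phenyl]-2,3,2',3'-tetrahydro-[5,2'-bibenzofuran]-3,3'-dicarboxylate, via cis,cis-diester 13 (not isolated)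
Conditions: [Ru(cod)(2-methylallyl)2] (10 mol%), SINpEt·HBF4 (20 mol%, using the enantiomer that gives 2R,2'R), KOt-Bu (25 mol%), toluene, 70 °C (catalyst preformation); then 12, H2 (80 bar), toluene, 40 °C; vent; DBU (3 equiv), 70 °C
Reagents that add atoms: none
Why: Proposed new method: the C2=C3 bond of each benzofuran is its least aromatic π-bond (an enol-ether/enoate), and a chiral Ru–bis(NHC) catalyst, which is known to hydrogenate 2-arylbenzofurans at the furan ring with high face selectivity, should add H2 syn to the same face of both rings, setting C2 and C2' as R (cis,cis-13, with the mismatched diastereomer removed by chromatography and the ee raised by the two independent catalyst-controlled events, Horeau principle); DBU then epimerises only C3 and C3' through the ester enolates to the more stable trans arrangement, C2 being fixed because the phenol is acylated and E1cB ring opening would be a disfavoured retro-5-endo-trig process; the closest known reaction types are the Ru–NHC asymmetric hydrogenation of 2-substituted benzofurans and the base epimerisation of cis-2-aryl-2,3-dihydrobenzofuran-3-carboxylates.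

Step 8
Reactants: 14 diethyl (2R,3R,2'R,3'R)-5'-chloro-7,7'-dimethoxy-2-[3-methoxy-4-(pivaloyloxy)phenyl]-2,3,2',3'-tetrahydro-[5,2'-bibenzofuran]-3,3'-dicarboxylate
Product: 15 4-[(2R,3S)-5-[(2R,3S)-5-chloro-3-(hydroxymethyl)-7-methoxy-2,3-dihydrobenzofuran-2-yl]-3-(hydroxymethyl)-7-methoxy-2,3-dihydrobenzofuran-2-yl]-2-methoxyphenol
Conditions: LiAlH4 (6 equiv), THF, 0 °C; Rochelle salt work-up
Reagents that add atoms: none
Why: Hydride reduction converts both esters to CH2OH and cleaves the aryl pivalate in the same operation, leaving Ar–Cl and the benzylic aryl ethers intact; no stereocentre is touched (C3 changes from R to S only through CIP priorities) and C3 is no longer epimerisable afterwards.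

Step 9
Reactants: 15 4-[(2R,3S)-5-[(2R,3S)-5-chloro-3-(hydroxymethyl)-7-methoxy-2,3-dihydrobenzofuran-2-yl]-3-(hydroxymethyl)-7-methoxy-2,3-dihydrobenzofuran-2-yl]-2-methoxyphenol; 16 (E)-3-(4,4,5,5-tetramethyl-1,3,2-dioxaborolan-2-yl)prop-2-en-1-ol (1.5 equiv)
Product: 17 4-[(2R,3S)-3-(hydroxymethyl)-5-[(2R,3S)-3-(hydroxymethyl)-5-[(E)-3-hydroxyprop-1-enyl]-7-methoxy-2,3-dihydrobenzofuran-2-yl]-7-methoxy-2,3-dihydrobenzofuran-2-yl]-2-methoxyphenol (target)
Conditions: XPhos Pd G3 (5 mol%), K3PO4 (4 equiv), THF/H2O 4:1 (degassed), 60 °C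
Reagents that add atoms: none
Why: Suzuki–Miyaura coupling with a bulky biarylphosphine activates the electron-rich aryl chloride and transfers the alkenyl group with retention of E geometry, tolerating the free phenol and alcohols, and the C3-locked stereocentres cannot scramble under the mild phosphate base.

**Compound list**
1 | 4-iodo-2-methoxyphenol | COc1cc(I)ccc1O | starting material
2 | 4-iodo-2-methoxyphenyl pivalate | COc1cc(I)ccc1OC(=O)C(C)(C)C | intermediate
3 | o-vanillin (2-hydroxy-3-methoxybenzaldehyde) | COc1cccc(C=O)c1O | starting material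
4 | 5-chloro-2-hydroxy-3-methoxybenzaldehyde | COc1cc(Cl)cc(C=O)c1O | intermediate
5 | ethyl diazoacetate | CCOC(=O)C=[N+]=[N-] | starting material
6 | ethyl 5-chloro-2-hydroxy-7-methoxy-2,3-dihydrobenzofuran-3-carboxylate (cyclic hemiacetal, diastereomer mixture) | CCOC(=O)C1C(O)Oc2c(OC)cc(Cl)cc12 | intermediate (not isolated)
7 | ethyl 5-chloro-7-methoxybenzofuran-3-carboxylate | CCOC(=O)c1coc2c(OC)cc(Cl)cc12 | intermediate
8 | 5-bromo-2-hydroxy-3-methoxybenzaldehyde | COc1cc(Br)cc(C=O)c1O | starting material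
9 | ethyl 5-bromo-2-hydroxy-7-methoxy-2,3-dihydrobenzofuran-3-carboxylate (cyclic hemiacetal, diastereomer mixture) | CCOC(=O)C1C(O)Oc2c(OC)cc(Br)cc12 | intermediate (not isolated)
10 | ethyl 5-bromo-7-methoxybenzofuran-3-carboxylate | CCOC(=O)c1coc2c(OC)cc(Br)cc12 | intermediate
11 | ethyl 5-bromo-7-methoxy-2-[3-methoxy-4-(pivaloyloxy)phenyl]benzofuran-3-carboxylate | COc1cc(-c2oc3c(OC)cc(Br)cc3c2C(=O)OCC)ccc1OC(=O)C(C)(C)C | intermediate
12 | diethyl 5'-chloro-7,7'-dimethoxy-2-[3-methoxy-4-(pivaloyloxy)phenyl]-[5,2'-bibenzofuran]-3,3'-dicarboxylate | COc1cc(-c2oc3c(OC)cc(-c4oc5c(OC)cc(Cl)cc5c4C(=O)OCC)cc3c2C(=O)OCC)ccc1OC(=O)C(C)(C)C | intermediate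
13 | diethyl (2R,3S,2'R,3'S)-5'-chloro-7,7'-dimethoxy-2-[3-methoxy-4-(pivaloyloxy)phenyl]-2,3,2',3'-tetrahydro-[5,2'-bibenzofuran]-3,3'-dicarboxylate (cis,cis) | COc1cc([C@@H]2Oc3c(OC)cc([C@@H]4Oc5c(OC)cc(Cl)cc5[C@@H]4C(=O)OCC)cc3[C@@H]2C(=O)OCC)ccc1OC(=O)C(C)(C)C | intermediate (not isolated)
14 | diethyl (2R,3R,2'R,3'R)-5'-chloro-7,7'-dimethoxy-2-[3-methoxy-4-(pivaloyloxy)phenyl]-2,3,2',3'-tetrahydro-[5,2'-bibenzofuran]-3,3'-dicarboxylate (trans,trans) | COc1cc([C@@H]2Oc3c(OC)cc([C@@H]4Oc5c(OC)cc(Cl)cc5[C@H]4C(=O)OCC)cc3[C@H]2C(=O)OCC)ccc1OC(=O)C(C)(C)C | intermediate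
15 | 4-[(2R,3S)-5-[(2R,3S)-5-chloro-3-(hydroxymethyl)-7-methoxy-2,3-dihydrobenzofuran-2-yl]-3-(hydroxymethyl)-7-methoxy-2,3-dihydrobenzofuran-2-yl]-2-methoxyphenol | COc1cc([C@@H]2Oc3c(OC)cc([C@@H]4Oc5c(OC)cc(Cl)cc5[C@H]4CO)cc3[C@H]2CO)ccc1O | intermediate
16 | (E)-3-(4,4,5,5-tetramethyl-1,3,2-dioxaborolan-2-yl)prop-2-en-1-ol | OC/C=C/B1OC(C)(C)C(C)(C)O1 | starting material
17 | 4-[(2R,3S)-3-(hydroxymethyl)-5-[(2R,3S)-3-(hydroxymethyl)-5-[(E)-3-hydroxyprop-1-enyl]-7-methoxy-2,3-dihydrobenzofuran-2-yl]-7-methoxy-2,3-dihydrobenzofuran-2-yl]-2-methoxyphenol | COc1cc([C@@H]2Oc3c(OC)cc([C@@H]4Oc5c(OC)cc(/C=C/CO)cc5[C@H]4CO)cc3[C@H]2CO)ccc1O | target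

**Totals and risks**

Total step count: 9. Longest linear sequence: 6 steps (for example 8 → 10 → 11 → 12 → 14 → 15 → 17).

Most likely to fail, in order:

Step 7 (double asymmetric dearomative hydrogenation). The tetrasubstituted, ester-conjugated C2=C3 bonds may be unreactive or poorly discriminated. The fallback gives up catalyst control and sets out from 12. Mg turnings in MeOH/THF reduce both benzofuran enoates by single-electron transfer, a reaction known to give trans-2-aryl-2,3-dihydrobenzofuran-3-carboxylates. Methanolysis of the pivalate and ester exchange occur alongside, giving the all-trans dimethyl ester phenol stereoisomer mixture F1 (four isomers). Preparative chiral SFC isolates the (2R,3R,2'R,3'R)-dimethyl ester phenol F2, at most a quarter of the material. LiAlH4 in THF at 0 °C then gives the chloro triol, so the fallback returns to the route at 15.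

Step 5 (chemoselective C–H arylation beside an aryl bromide). The hindered, ester-flanked C2–H may react too slowly, or the bromide may start to couple. The fallback replaces catalytic C–H activation by stoichiometric metalation and sets out from 10. TMPZnCl·LiCl in THF at 25 °C zincates C2 (ester-directed, C–Br tolerated) to give (5-bromo-3-ethoxycarbonyl-7-methoxybenzofuran-2-yl)zinc chloride F3. Negishi coupling with 2 (Pd(PPh3)4, THF, rt) consumes only the C–I bond and returns to the route at 11.

Step 9 (Suzuki coupling of an unprotected, electron-rich aryl chloride). The free phenoxide and the triol may slow the coupling, or the boronate may protodeboronate. The fallback installs the side chain before the reduction and sets out from 14. Heck reaction with methyl acrylate (Pd2(dba)3, P(t-Bu)3·HBF4, Cy2NMe, dioxane, 100 °C) on the still fully protected diester gives the (E)-acrylate triester F4. Excess DIBAL-H in CH2Cl2 at −78 to 0 °C then reduces all three esters (the acrylate in the 1,2-sense) and cleaves the pivalate, so the fallback returns to the route at 17.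

**Further compounds**
F1 | step 7 | dimethyl 5'-chloro-2-(4-hydroxy-3-methoxyphenyl)-7,7'-dimethoxy-2,3,2',3'-tetrahydro-[5,2'-bibenzofuran]-3,3'-dicarboxylate, mixture of the four stereoisomers with both rings trans | COc1cc(C2Oc3c(OC)cc(C4Oc5c(OC)cc(Cl)cc5C4C(=O)OC)cc3C2C(=O)OC)ccc1O
F2 | step 7 | dimethyl (2R,3R,2'R,3'R)-5'-chloro-2-(4-hydroxy-3-methoxyphenyl)-7,7'-dimethoxy-2,3,2',3'-tetrahydro-[5,2'-bibenzofuran]-3,3'-dicarboxylate | COc1cc([C@@H]2Oc3c(OC)cc([C@@H]4Oc5c(OC)cc(Cl)cc5[C@H]4C(=O)OC)cc3[C@H]2C(=O)OC)ccc1O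
F3 | step 5 | (5-bromo-3-ethoxycarbonyl-7-methoxybenzofuran-2-yl)zinc chloride | CCOC(=O)c1c([Zn]Cl)oc2c(OC)cc(Br)cc12
F4 | step 9 | diethyl (2R,3R,2'R,3'R)-7,7'-dimethoxy-5'-[(E)-3-methoxy-3-oxoprop-1-enyl]-2-[3-methoxy-4-(pivaloyloxy)phenyl]-2,3,2',3'-tetrahydro-[5,2'-bibenzofuran]-3,3'-dicarboxylate | COc1cc([C@@H]2Oc3c(OC)cc([C@@H]4Oc5c(OC)cc(/C=C/C(=O)OC)cc5[C@H]4C(=O)OCC)cc3[C@H]2C(=O)OCC)ccc1OC(=O)C(C)(C)C
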